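**Retrosynthetic overview**
1. The allylic alcohol comes last, from a ring A methyl ester (reduction, oxidation, Wittig olefination, reduction), followed by global desilylation.
2. Each trans-dioxane ring is opened at its aryl C–O bond: intramolecular palladium-catalysed etherification of an o-bromoaryl ether, with retention, from a syn 2-aryloxy-1-arylpropane-1,3-diol.
3. Each diol comes from an intermolecular Evans syn-aldol between an N-(aryloxyacetyl)oxazolidinone boron enolate and an aryl aldehyde; this forms the C–C bond between the two dioxane stereocentres.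
4. Both enolate partners derive from one acid chloride, 2-[2-bromo-4-(methoxycarbonyl)phenoxy]acetyl chloride. The (R)-auxiliary gives the (2S,3S) unit, the (S)-auxiliary the (2R,3R) unit.
5. Ring order: ring C (purchased) → dioxane ring D on ring B → ester to aldehyde → second aldol → dioxane ring E on ring A.

Assumption: ring A carries the allylic alcohol, ring B is the central arene, ring C is the catechol; dioxane ring D joins rings B and C and is (2S,3S), dioxane ring E joins rings A and B and is (2R,3R). TBS = tert-butyldimethylsilyl, TBSO = its ether, Bn = benzyl. Simple metal alkoxide salts that exist only until the aqueous quench are not numbered.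

**Step 1**
Reactants: 1 methyl 3-bromo-4-hydroxybenzoate; 2 tert-butyl bromoacetate
Product: 3 tert-butyl 2-[2-bromo-4-(methoxycarbonyl)phenoxy]acetate
Conditions: K2CO3, DMF, rt
Reagents that add atoms: none
Why: Williamson ether synthesis, in which the acidic phenol is alkylated cleanly by the primary α-bromo ester and the tert-butyl ester stays distinguishable from the methyl benzoate.

**Step 2**
Reactants: 3 tert-butyl 2-[2-bromo-4-(methoxycarbonyl)phenoxy]acetate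
Product: 4 2-[2-bromo-4-(methoxycarbonyl)phenoxy]acetic acid
Conditions: CF3CO2H, CH2Cl2, rt
Reagents that add atoms: none
Why: Acid-mediated tert-butyl ester cleavage (loss of 2-methylpropene) leaves the methyl benzoate and the aryl ether untouched.

**Step 3**
Reactants: 4 2-[2-bromo-4-(methoxycarbonyl)phenoxy]acetic acid
Product: 5 2-[2-bromo-4-(methoxycarbonyl)phenoxy]acetyl chloride
Conditions: (COCl)2, DMF (cat.), CH2Cl2, 0 °C → rt; concentrated, used crude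
Reagents that add atoms: oxalyl chloride, O=C(Cl)C(Cl)=O
Why: Acid chloride formation through the Vilsmeier-type chloroiminium catalyst is neutral enough to spare the methyl benzoate, and gives one batch of acylating agent for both auxiliaries.

**Step 4**
Reactants: 5 2-[2-bromo-4-(methoxycarbonyl)phenoxy]acetyl chloride; 6 (4R)-4-benzyl-1,3-oxazolidin-2-one
Product: 8 methyl 4-{2-[(4R)-4-benzyl-2-oxo-1,3-oxazolidin-3-yl]-2-oxoethoxy}-3-bromobenzoate, via N-lithio oxazolidinone 7 (not isolated)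
Conditions: 6, n-BuLi (1.0 equiv), THF, −78 °C; then 5, −78 → 0 °C
Reagents that add atoms: none
Why: N-acylation of the lithiated Evans oxazolidinone, in which the acid chloride reacts far faster than the methyl benzoate and the weakly basic lithium imidate does not touch the aryl bromide.

**Step 5**
Reactants: 8 methyl 4-{2-[(4R)-4-benzyl-2-oxo-1,3-oxazolidin-3-yl]-2-oxoethoxy}-3-bromobenzoate; 9 3,4-bis(benzyloxy)benzaldehyde
Product: 12 methyl 4-{[(2R,3S)-1-[(4R)-4-benzyl-2-oxo-1,3-oxazolidin-3-yl]-3-[3,4-bis(benzyloxy)phenyl]-3-hydroxy-1-oxopropan-2-yl]oxy}-3-bromobenzoate, via Z-boron enolate 10 (not isolated), via boron aldolate 11 (not isolated)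
Conditions: n-Bu2BOTf, i-Pr2NEt, CH2Cl2, −78 → 0 °C; then 9, −78 → 0 °C; then pH 7 buffer, MeOH, 30% H2O2, 0 °C
Reagents that add atoms: none
Why: Evans syn-aldol, in which the Z-boron enolate adds to the aldehyde through a Zimmerman–Traxler chair on the face away from the benzyl group of the (R)-auxiliary, setting both new stereocentres (2R,3S, syn) in the C–C bond-forming event.

**Step 6**
Reactants: 12 the syn aldol adduct
Product: 13 methyl 4-{[(1S,2S)-1-[3,4-bis(benzyloxy)phenyl]-1,3-dihydroxypropan-2-yl]oxy}-3-bromobenzoate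
Conditions: LiBH4, MeOH (2 equiv), THF, 0 °C
Reagents that add atoms: none
Why: Reductive cleavage of the Evans auxiliary, in which the activated imide carbonyl is reduced far faster at 0 °C than the methyl benzoate and neither stereocentre is touched.

**Step 7**
Reactants: 13 the (1S,2S) diol
Product: 14 methyl 4-{[(1S,2S)-1-[3,4-bis(benzyloxy)phenyl]-3-(TBSO)-1-hydroxypropan-2-yl]oxy}-3-bromobenzoate
Conditions: TBSCl (1.1 equiv), imidazole, CH2Cl2, 0 °C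
Reagents that add atoms: tert-butyldimethylsilyl chloride (TBSCl), CC(C)(C)[Si](C)(C)Cl
Why: Selective silyl ether formation, in which the unhindered primary hydroxyl reacts much faster than the secondary benzylic one that is needed free for ring closure.

**Step 8**
Reactants: 14 the mono-TBS ether
Product: 15 methyl (2S,3S)-3-[3,4-bis(benzyloxy)phenyl]-2-[(TBSO)methyl]-2,3-dihydro-1,4-benzodioxine-6-carboxylate
Conditions: Pd(OAc)2 (5 mol%), 2-(di-tert-butylphosphino)-1,1'-binaphthyl (6 mol%), Cs2CO3, toluene, 80 °C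
Reagents that add atoms: none
Why: Buchwald-type palladium-catalysed intramolecular aryl C–O coupling, in which the new bond forms at the arene carbon so both stereocentres are retained and the syn (1S,2S) alcohol gives the trans (2S,3S) dioxane ring D.

**Step 9**
Reactants: 15 the ring D methyl ester
Product: 16 [(2S,3S)-3-[3,4-bis(benzyloxy)phenyl]-2-[(TBSO)methyl]-2,3-dihydro-1,4-benzodioxin-6-yl]methanol
Conditions: i-Bu2AlH, CH2Cl2, −78 → 0 °C; aq. KNaC4H4O6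
Reagents that add atoms: none
Why: Aluminium hydride reduction of the ester to the benzylic alcohol, to which silyl ethers, benzyl ethers and the dioxane ring are inert.

**Step 10**
Reactants: 16 the benzylic alcohol
Product: 17 (2S,3S)-3-[3,4-bis(benzyloxy)phenyl]-2-[(TBSO)methyl]-2,3-dihydro-1,4-benzodioxine-6-carbaldehyde
Conditions: MnO2, CH2Cl2, rt
Reagents that add atoms: none
Why: MnO2 oxidation is selective for benzylic alcohols and stops at the aldehyde under neutral conditions.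

**Step 11**
Reactants: 5 2-[2-bromo-4-(methoxycarbonyl)phenoxy]acetyl chloride; 18 (4S)-4-benzyl-1,3-oxazolidin-2-one
Product: 20 methyl 4-{2-[(4S)-4-benzyl-2-oxo-1,3-oxazolidin-3-yl]-2-oxoethoxy}-3-bromobenzoate, via N-lithio oxazolidinone 19 (not isolated)
Conditions: 18, n-BuLi (1.0 equiv), THF, −78 °C; then 5, −78 → 0 °C
Reagents that add atoms: none
Why: The same N-acylation of a lithiated oxazolidinone as in step 4, now with the enantiomeric auxiliary needed for the (2R,3R) ring.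

**Step 12**
Reactants: 20 the (S)-imide; 17 the ring D aldehyde
Product: 23 methyl 4-{[(2S,3R)-1-[(4S)-4-benzyl-2-oxo-1,3-oxazolidin-3-yl]-3-[(2S,3S)-3-[3,4-bis(benzyloxy)phenyl]-2-[(TBSO)methyl]-2,3-dihydro-1,4-benzodioxin-6-yl]-3-hydroxy-1-oxopropan-2-yl]oxy}-3-bromobenzoate, via Z-boron enolate 21 (not isolated), via boron aldolate 22 (not isolated)
Conditions: 20 (1.3 equiv), n-Bu2BOTf, i-Pr2NEt, CH2Cl2, −78 → 0 °C; then 17, −78 → 0 °C; then pH 7 buffer, MeOH, 30% H2O2, 0 °C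
Reagents that add atoms: none
Why: Evans syn-aldol joining the two fragments, in which the (S)-auxiliary alone controls the Zimmerman–Traxler chair (the stereocentres of 17 are remote) and sets the (2S,3R) syn pair that becomes ring E.

**Step 13**
Reactants: 23 the second syn aldol adduct
Product: 24 methyl 4-{[(1R,2R)-1-[(2S,3S)-3-[3,4-bis(benzyloxy)phenyl]-2-[(TBSO)methyl]-2,3-dihydro-1,4-benzodioxin-6-yl]-1,3-dihydroxypropan-2-yl]oxy}-3-bromobenzoate
Conditions: LiBH4, MeOH (2 equiv), THF, 0 °C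
Reagents that add atoms: none
Why: Reductive cleavage of the Evans auxiliary as in step 6, with the imide reduced chemoselectively over the methyl benzoate and no stereocentre affected.

**Step 14**
Reactants: 24 the (1R,2R) diol
Product: 25 methyl 4-{[(1R,2R)-1-[(2S,3S)-3-[3,4-bis(benzyloxy)phenyl]-2-[(TBSO)methyl]-2,3-dihydro-1,4-benzodioxin-6-yl]-3-(TBSO)-1-hydroxypropan-2-yl]oxy}-3-bromobenzoate
Conditions: TBSCl (1.1 equiv), imidazole, CH2Cl2, 0 °C
Reagents that add atoms: tert-butyldimethylsilyl chloride (TBSCl), CC(C)(C)[Si](C)(C)Cl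
Why: Selective primary silyl ether formation as in step 7, leaving the secondary benzylic hydroxyl free.

**Step 15**
Reactants: 25 the bromo alcohol
Product: 26 methyl (2R,3R)-3-[(2S,3S)-3-[3,4-bis(benzyloxy)phenyl]-2-[(TBSO)methyl]-2,3-dihydro-1,4-benzodioxin-6-yl]-2-[(TBSO)methyl]-2,3-dihydro-1,4-benzodioxine-6-carboxylate
Conditions: Pd(OAc)2 (5 mol%), 2-(di-tert-butylphosphino)-1,1'-binaphthyl (6 mol%), Cs2CO3, toluene, 80 °C
Reagents that add atoms: none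
Why: Buchwald-type palladium-catalysed intramolecular aryl C–O coupling with retention, so the syn (1R,2R) alcohol gives the trans (2R,3R) dioxane ring E.

**Step 16**
Reactants: 26 the bis-benzodioxane dibenzyl ether
Product: 27 methyl (2R,3R)-3-[(2S,3S)-3-(3,4-dihydroxyphenyl)-2-[(TBSO)methyl]-2,3-dihydro-1,4-benzodioxin-6-yl]-2-[(TBSO)methyl]-2,3-dihydro-1,4-benzodioxine-6-carboxylate
Conditions: H2 (1 atm), 10% Pd/C, EtOAc, rt
Reagents that add atoms: none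
Why: Catalytic hydrogenolysis cleaves the two primary benzyl aryl ethers much faster than the hindered secondary benzylic C–O bonds of the dioxane rings, and is placed here because no alkene or aryl bromide is present.

**Step 17**
Reactants: 27 the catechol
Product: 28 methyl (2R,3R)-3-[(2S,3S)-3-[3,4-bis(TBSO)phenyl]-2-[(TBSO)methyl]-2,3-dihydro-1,4-benzodioxin-6-yl]-2-[(TBSO)methyl]-2,3-dihydro-1,4-benzodioxine-6-carboxylate
Conditions: TBSCl (3 equiv), imidazole, DMF, rt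
Reagents that add atoms: tert-butyldimethylsilyl chloride (TBSCl), CC(C)(C)[Si](C)(C)Cl
Why: Silylation of both phenols gives a protecting-group set that survives hydride, MnO2 and Wittig steps and falls off in one fluoride step that spares the alkene.

**Step 18**
Reactants: 28 the tetrasilyl methyl ester
Product: 29 [(2R,3R)-3-[(2S,3S)-3-[3,4-bis(TBSO)phenyl]-2-[(TBSO)methyl]-2,3-dihydro-1,4-benzodioxin-6-yl]-2-[(TBSO)methyl]-2,3-dihydro-1,4-benzodioxin-6-yl]methanol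
Conditions: i-Bu2AlH, CH2Cl2, −78 °C; aq. KNaC4H4O6
Reagents that add atoms: none
Why: Aluminium hydride reduction of the ester to the benzylic alcohol at low temperature, where aryl and alkyl silyl ethers are stable.

**Step 19**
Reactants: 29 the benzylic alcohol
Product: 30 (2R,3R)-3-[(2S,3S)-3-[3,4-bis(TBSO)phenyl]-2-[(TBSO)methyl]-2,3-dihydro-1,4-benzodioxin-6-yl]-2-[(TBSO)methyl]-2,3-dihydro-1,4-benzodioxine-6-carbaldehyde
Conditions: MnO2, CH2Cl2, rt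
Reagents that add atoms: none
Why: Neutral MnO2 oxidation of the benzylic alcohol to the aldehyde, which the protected catechol tolerates.

**Step 20**
Reactants: 30 the ring A aldehyde; 31 ethyl (triphenylphosphoranylidene)acetate
Product: 32 ethyl (E)-3-[(2R,3R)-3-[(2S,3S)-3-[3,4-bis(TBSO)phenyl]-2-[(TBSO)methyl]-2,3-dihydro-1,4-benzodioxin-6-yl]-2-[(TBSO)methyl]-2,3-dihydro-1,4-benzodioxin-6-yl]prop-2-enoate
Conditions: toluene, 80 °C
Reagents that add atoms: none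
Why: Wittig olefination with a stabilised ylide under base-free conditions gives the (E)-cinnamate with high selectivity and does not disturb aryl silyl ethers.

**Step 21**
Reactants: 32 the (E)-cinnamate
Product: 33 (E)-3-[(2R,3R)-3-[(2S,3S)-3-[3,4-bis(TBSO)phenyl]-2-[(TBSO)methyl]-2,3-dihydro-1,4-benzodioxin-6-yl]-2-[(TBSO)methyl]-2,3-dihydro-1,4-benzodioxin-6-yl]prop-2-en-1-ol
Conditions: i-Bu2AlH, CH2Cl2, −78 °C; aq. KNaC4H4O6
Reagents that add atoms: none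
Why: 1,2-Reduction of the unsaturated ester by i-Bu2AlH at −78 °C gives the allylic alcohol with the alkene geometry intact.

**Step 22**
Reactants: 33 the tetrasilyl allylic alcohol
Product: 34 (E)-3-[(2R,3R)-3-[(2S,3S)-3-(3,4-dihydroxyphenyl)-2-(hydroxymethyl)-2,3-dihydro-1,4-benzodioxin-6-yl]-2-(hydroxymethyl)-2,3-dihydro-1,4-benzodioxin-6-yl]prop-2-en-1-ol
Conditions: Bu4NF, AcOH (1:1), THF, 0 °C → rt, argon
Reagents that add atoms: none
Why: Fluoride-mediated desilylation buffered with acetic acid removes all four silyl groups under near-neutral conditions that spare the acid-sensitive cinnamyl alcohol and the oxidation-prone catechol.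

**Compound list**
1 | methyl 3-bromo-4-hydroxybenzoate | COC(=O)c1ccc(O)c(Br)c1 | starting material
2 | tert-butyl bromoacetate | CC(C)(C)OC(=O)CBr | starting material
3 | tert-butyl 2-[2-bromo-4-(methoxycarbonyl)phenoxy]acetate | COC(=O)c1ccc(OCC(=O)OC(C)(C)C)c(Br)c1 | intermediate
4 | 2-[2-bromo-4-(methoxycarbonyl)phenoxy]acetic acid | COC(=O)c1ccc(OCC(O)=O)c(Br)c1 | intermediate
5 | 2-[2-bromo-4-(methoxycarbonyl)phenoxy]acetyl chloride | COC(=O)c1ccc(OCC(Cl)=O)c(Br)c1 | intermediate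
6 | (4R)-4-benzyl-1,3-oxazolidin-2-one | O=C1N[C@H](Cc2ccccc2)CO1 | starting material
7 | lithium (4R)-4-benzyl-2-oxo-1,3-oxazolidin-3-ide (N-lithio derivative of 6) | [Li]N1[C@H](Cc2ccccc2)COC1=O | intermediate
8 | methyl 4-{2-[(4R)-4-benzyl-2-oxo-1,3-oxazolidin-3-yl]-2-oxoethoxy}-3-bromobenzoate | COC(=O)c1ccc(OCC(=O)N2[C@H](Cc3ccccc3)COC2=O)c(Br)c1 | intermediate
9 | 3,4-bis(benzyloxy)benzaldehyde | O=Cc1ccc(OCc2ccccc2)c(OCc2ccccc2)c1 | starting material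
10 | methyl 4-{[(Z)-2-[(4R)-4-benzyl-2-oxo-1,3-oxazolidin-3-yl]-2-[(dibutylboranyl)oxy]ethenyl]oxy}-3-bromobenzoate (Z-boron enolate of 8) | CCCCB(CCCC)O/C(=C\Oc1ccc(cc1Br)C(=O)OC)N1[C@H](Cc2ccccc2)COC1=O | intermediate
11 | O-dibutylboranyl aldolate of 12, (2R,3S) | c1ccccc1COc1ccc(cc1OCc1ccccc1)[C@H](OB(CCCC)CCCC)[C@@H](Oc1ccc(cc1Br)C(=O)OC)C(=O)N1[C@H](Cc2ccccc2)COC1=O | intermediate
12 | methyl 4-{[(2R,3S)-1-[(4R)-4-benzyl-2-oxo-1,3-oxazolidin-3-yl]-3-[3,4-bis(benzyloxy)phenyl]-3-hydroxy-1-oxopropan-2-yl]oxy}-3-bromobenzoate | c1ccccc1COc1ccc(cc1OCc1ccccc1)[C@H](O)[C@@H](Oc1ccc(cc1Br)C(=O)OC)C(=O)N1[C@H](Cc2ccccc2)COC1=O | intermediate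
13 | methyl 4-{[(1S,2S)-1-[3,4-bis(benzyloxy)phenyl]-1,3-dihydroxypropan-2-yl]oxy}-3-bromobenzoate | c1ccccc1COc1ccc(cc1OCc1ccccc1)[C@H](O)[C@@H](Oc1ccc(cc1Br)C(=O)OC)CO | intermediate
14 | methyl 4-{[(1S,2S)-1-[3,4-bis(benzyloxy)phenyl]-3-(TBSO)-1-hydroxypropan-2-yl]oxy}-3-bromobenzoate | c1ccccc1COc1ccc(cc1OCc1ccccc1)[C@H](O)[C@@H](Oc1ccc(cc1Br)C(=O)OC)CO[Si](C)(C)C(C)(C)C | intermediate
15 | methyl (2S,3S)-3-[3,4-bis(benzyloxy)phenyl]-2-[(TBSO)methyl]-2,3-dihydro-1,4-benzodioxine-6-carboxylate | c1ccccc1COc1ccc(cc1OCc1ccccc1)[C@@H]1Oc2cc(ccc2O[C@H]1CO[Si](C)(C)C(C)(C)C)C(=O)OC | intermediate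
16 | [(2S,3S)-3-[3,4-bis(benzyloxy)phenyl]-2-[(TBSO)methyl]-2,3-dihydro-1,4-benzodioxin-6-yl]methanol | c1ccccc1COc1ccc(cc1OCc1ccccc1)[C@@H]1Oc2cc(ccc2O[C@H]1CO[Si](C)(C)C(C)(C)C)CO | intermediate
17 | (2S,3S)-3-[3,4-bis(benzyloxy)phenyl]-2-[(TBSO)methyl]-2,3-dihydro-1,4-benzodioxine-6-carbaldehyde | c1ccccc1COc1ccc(cc1OCc1ccccc1)[C@@H]1Oc2cc(ccc2O[C@H]1CO[Si](C)(C)C(C)(C)C)C=O | intermediate
18 | (4S)-4-benzyl-1,3-oxazolidin-2-one | O=C1N[C@@H](Cc2ccccc2)CO1 | starting material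
19 | lithium (4S)-4-benzyl-2-oxo-1,3-oxazolidin-3-ide (N-lithio derivative of 18) | [Li]N1[C@@H](Cc2ccccc2)COC1=O | intermediate
20 | methyl 4-{2-[(4S)-4-benzyl-2-oxo-1,3-oxazolidin-3-yl]-2-oxoethoxy}-3-bromobenzoate | COC(=O)c1ccc(OCC(=O)N2[C@@H](Cc3ccccc3)COC2=O)c(Br)c1 | intermediate
21 | methyl 4-{[(Z)-2-[(4S)-4-benzyl-2-oxo-1,3-oxazolidin-3-yl]-2-[(dibutylboranyl)oxy]ethenyl]oxy}-3-bromobenzoate (Z-boron enolate of 20) | CCCCB(CCCC)O/C(=C\Oc1ccc(cc1Br)C(=O)OC)N1[C@@H](Cc2ccccc2)COC1=O | intermediate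
22 | O-dibutylboranyl aldolate of 23, (2S,3R) | c1ccccc1COc1ccc(cc1OCc1ccccc1)[C@@H]1Oc2cc(ccc2O[C@H]1CO[Si](C)(C)C(C)(C)C)[C@@H](OB(CCCC)CCCC)[C@H](Oc1ccc(cc1Br)C(=O)OC)C(=O)N1[C@@H](Cc2ccccc2)COC1=O | intermediate
23 | methyl 4-{[(2S,3R)-1-[(4S)-4-benzyl-2-oxo-1,3-oxazolidin-3-yl]-3-[(2S,3S)-3-[3,4-bis(benzyloxy)phenyl]-2-[(TBSO)methyl]-2,3-dihydro-1,4-benzodioxin-6-yl]-3-hydroxy-1-oxopropan-2-yl]oxy}-3-bromobenzoate | c1ccccc1COc1ccc(cc1OCc1ccccc1)[C@@H]1Oc2cc(ccc2O[C@H]1CO[Si](C)(C)C(C)(C)C)[C@@H](O)[C@H](Oc1ccc(cc1Br)C(=O)OC)C(=O)N1[C@@H](Cc2ccccc2)COC1=O | intermediate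
24 | methyl 4-{[(1R,2R)-1-[(2S,3S)-3-[3,4-bis(benzyloxy)phenyl]-2-[(TBSO)methyl]-2,3-dihydro-1,4-benzodioxin-6-yl]-1,3-dihydroxypropan-2-yl]oxy}-3-bromobenzoate | c1ccccc1COc1ccc(cc1OCc1ccccc1)[C@@H]1Oc2cc(ccc2O[C@H]1CO[Si](C)(C)C(C)(C)C)[C@@H](O)[C@H](Oc1ccc(cc1Br)C(=O)OC)CO | intermediate
25 | methyl 4-{[(1R,2R)-1-[(2S,3S)-3-[3,4-bis(benzyloxy)phenyl]-2-[(TBSO)methyl]-2,3-dihydro-1,4-benzodioxin-6-yl]-3-(TBSO)-1-hydroxypropan-2-yl]oxy}-3-bromobenzoate | c1ccccc1COc1ccc(cc1OCc1ccccc1)[C@@H]1Oc2cc(ccc2O[C@H]1CO[Si](C)(C)C(C)(C)C)[C@@H](O)[C@H](Oc1ccc(cc1Br)C(=O)OC)CO[Si](C)(C)C(C)(C)C | intermediate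
26 | methyl (2R,3R)-3-[(2S,3S)-3-[3,4-bis(benzyloxy)phenyl]-2-[(TBSO)methyl]-2,3-dihydro-1,4-benzodioxin-6-yl]-2-[(TBSO)methyl]-2,3-dihydro-1,4-benzodioxine-6-carboxylate | c1ccccc1COc1ccc(cc1OCc1ccccc1)[C@@H]1Oc2cc(ccc2O[C@H]1CO[Si](C)(C)C(C)(C)C)[C@H]1Oc2cc(ccc2O[C@@H]1CO[Si](C)(C)C(C)(C)C)C(=O)OC | intermediate
27 | methyl (2R,3R)-3-[(2S,3S)-3-(3,4-dihydroxyphenyl)-2-[(TBSO)methyl]-2,3-dihydro-1,4-benzodioxin-6-yl]-2-[(TBSO)methyl]-2,3-dihydro-1,4-benzodioxine-6-carboxylate | Oc1ccc(cc1O)[C@@H]1Oc2cc(ccc2O[C@H]1CO[Si](C)(C)C(C)(C)C)[C@H]1Oc2cc(ccc2O[C@@H]1CO[Si](C)(C)C(C)(C)C)C(=O)OC | intermediate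
28 | methyl (2R,3R)-3-[(2S,3S)-3-[3,4-bis(TBSO)phenyl]-2-[(TBSO)methyl]-2,3-dihydro-1,4-benzodioxin-6-yl]-2-[(TBSO)methyl]-2,3-dihydro-1,4-benzodioxine-6-carboxylate | CC(C)(C)[Si](C)(C)Oc1ccc(cc1O[Si](C)(C)C(C)(C)C)[C@@H]1Oc2cc(ccc2O[C@H]1CO[Si](C)(C)C(C)(C)C)[C@H]1Oc2cc(ccc2O[C@@H]1CO[Si](C)(C)C(C)(C)C)C(=O)OC | intermediate
29 | [(2R,3R)-3-[(2S,3S)-3-[3,4-bis(TBSO)phenyl]-2-[(TBSO)methyl]-2,3-dihydro-1,4-benzodioxin-6-yl]-2-[(TBSO)methyl]-2,3-dihydro-1,4-benzodioxin-6-yl]methanol | CC(C)(C)[Si](C)(C)Oc1ccc(cc1O[Si](C)(C)C(C)(C)C)[C@@H]1Oc2cc(ccc2O[C@H]1CO[Si](C)(C)C(C)(C)C)[C@H]1Oc2cc(ccc2O[C@@H]1CO[Si](C)(C)C(C)(C)C)CO | intermediate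
30 | (2R,3R)-3-[(2S,3S)-3-[3,4-bis(TBSO)phenyl]-2-[(TBSO)methyl]-2,3-dihydro-1,4-benzodioxin-6-yl]-2-[(TBSO)methyl]-2,3-dihydro-1,4-benzodioxine-6-carbaldehyde | CC(C)(C)[Si](C)(C)Oc1ccc(cc1O[Si](C)(C)C(C)(C)C)[C@@H]1Oc2cc(ccc2O[C@H]1CO[Si](C)(C)C(C)(C)C)[C@H]1Oc2cc(ccc2O[C@@H]1CO[Si](C)(C)C(C)(C)C)C=O | intermediate
31 | ethyl (triphenylphosphoranylidene)acetate | CCOC(=O)C=P(c1ccccc1)(c1ccccc1)c1ccccc1 | starting material
32 | ethyl (E)-3-[(2R,3R)-3-[(2S,3S)-3-[3,4-bis(TBSO)phenyl]-2-[(TBSO)methyl]-2,3-dihydro-1,4-benzodioxin-6-yl]-2-[(TBSO)methyl]-2,3-dihydro-1,4-benzodioxin-6-yl]prop-2-enoate | CC(C)(C)[Si](C)(C)Oc1ccc(cc1O[Si](C)(C)C(C)(C)C)[C@@H]1Oc2cc(ccc2O[C@H]1CO[Si](C)(C)C(C)(C)C)[C@H]1Oc2cc(ccc2O[C@@H]1CO[Si](C)(C)C(C)(C)C)/C=C/C(=O)OCC | intermediate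
33 | (E)-3-[(2R,3R)-3-[(2S,3S)-3-[3,4-bis(TBSO)phenyl]-2-[(TBSO)methyl]-2,3-dihydro-1,4-benzodioxin-6-yl]-2-[(TBSO)methyl]-2,3-dihydro-1,4-benzodioxin-6-yl]prop-2-en-1-ol | CC(C)(C)[Si](C)(C)Oc1ccc(cc1O[Si](C)(C)C(C)(C)C)[C@@H]1Oc2cc(ccc2O[C@H]1CO[Si](C)(C)C(C)(C)C)[C@H]1Oc2cc(ccc2O[C@@H]1CO[Si](C)(C)C(C)(C)C)/C=C/CO | intermediate
34 | (E)-3-[(2R,3R)-3-[(2S,3S)-3-(3,4-dihydroxyphenyl)-2-(hydroxymethyl)-2,3-dihydro-1,4-benzodioxin-6-yl]-2-(hydroxymethyl)-2,3-dihydro-1,4-benzodioxin-6-yl]prop-2-en-1-ol | Oc1ccc(cc1O)[C@@H]1Oc2cc(ccc2O[C@H]1CO)[C@H]1Oc2cc(ccc2O[C@@H]1CO)/C=C/CO | target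

**Step count and risks**
Total steps: 22. Longest linear sequence: 21 steps (steps 1–10, then 12–22; step 11 is a one-step branch from compound 5).

Most likely to fail, with fallbacks:

Step 6 (the same reduction recurs in step 13). LiBH4 may also reduce part of the methyl benzoate. The fallback sets out from 12 and comes back at 13. The auxiliary is hydrolysed with LiOH/H2O2 (THF/H2O, 0 °C) to (2R,3S)-3-[3,4-bis(benzyloxy)phenyl]-2-[2-bromo-4-(methoxycarbonyl)phenoxy]-3-hydroxypropanoic acid F1. BH3·SMe2 (THF, 0 °C → rt) then reduces only the carboxylic acid, not the ester, to give diol 13.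

Step 8 (the same closure recurs in step 15). The palladium alkoxide of the hindered secondary benzylic alcohol may undergo β-hydride elimination to the ketone, or the bromide may be reduced off. The fallback sets out from 14 and comes back at 15, replacing the aryl C–O coupling by closure at the benzylic carbon. Miyaura borylation (PdCl2(dppf), bis(pinacolato)diboron, KOAc, dioxane, 80 °C) gives methyl 4-{[(1S,2S)-1-[3,4-bis(benzyloxy)phenyl]-3-(TBSO)-1-hydroxypropan-2-yl]oxy}-3-(4,4,5,5-tetramethyl-1,3,2-dioxaborolan-2-yl)benzoate F2. Oxidation (NaBO3·4H2O, THF/H2O, rt) gives methyl 4-{[(1S,2S)-1-[3,4-bis(benzyloxy)phenyl]-3-(TBSO)-1-hydroxypropan-2-yl]oxy}-3-hydroxybenzoate F3. Camphorsulfonic acid (10 mol%, CH2Cl2, 0 °C → rt) then ionises the p-benzyloxybenzylic alcohol and the neighbouring phenol traps the cation. Under these reversible conditions the diequatorial trans ring 15 should predominate; this closure is not stereospecific, and the minor cis isomer is removed by chromatography.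

Step 12. The boron enolate may add sluggishly or with lower selectivity to the bulky, electron-rich aldehyde 17. The fallback sets out from 4 and 17 and comes back at 24, using a titanium enolate of a thiazolidinethione in place of the boron enolate. Acid 4 is coupled (EDC·HCl, DMAP, CH2Cl2) with (4S)-4-benzyl-1,3-thiazolidine-2-thione to give methyl 4-{2-[(4S)-4-benzyl-2-thioxo-1,3-thiazolidin-3-yl]-2-oxoethoxy}-3-bromobenzoate F4. A Crimmins-type titanium aldol (TiCl4 1.05 equiv, i-Pr2NEt 1.1 equiv, N-methyl-2-pyrrolidinone 1 equiv, CH2Cl2, 0 °C, then 17) gives methyl 4-{[(2S,3R)-1-[(4S)-4-benzyl-2-thioxo-1,3-thiazolidin-3-yl]-3-[(2S,3S)-3-[3,4-bis(benzyloxy)phenyl]-2-[(TBSO)methyl]-2,3-dihydro-1,4-benzodioxin-6-yl]-3-hydroxy-1-oxopropan-2-yl]oxy}-3-bromobenzoate F5 in the same syn sense; the more Lewis-acidic titanium enolate is more reactive toward the hindered aldehyde. NaBH4 (THF/EtOH, 0 °C) cleaves the thioimide directly to diol 24, leaving the methyl benzoate untouched.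

**Further compounds**
F1 | step 6 | (2R,3S)-3-[3,4-bis(benzyloxy)phenyl]-2-[2-bromo-4-(methoxycarbonyl)phenoxy]-3-hydroxypropanoic acid | c1ccccc1COc1ccc(cc1OCc1ccccc1)[C@H](O)[C@@H](Oc1ccc(cc1Br)C(=O)OC)C(O)=O
F2 | step 8 | methyl 4-{[(1S,2S)-1-[3,4-bis(benzyloxy)phenyl]-3-(TBSO)-1-hydroxypropan-2-yl]oxy}-3-(4,4,5,5-tetramethyl-1,3,2-dioxaborolan-2-yl)benzoate | c1ccccc1COc1ccc(cc1OCc1ccccc1)[C@H](O)[C@@H](Oc1ccc(cc1B1OC(C)(C)C(C)(C)O1)C(=O)OC)CO[Si](C)(C)C(C)(C)C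
F3 | step 8 | methyl 4-{[(1S,2S)-1-[3,4-bis(benzyloxy)phenyl]-3-(TBSO)-1-hydroxypropan-2-yl]oxy}-3-hydroxybenzoate | c1ccccc1COc1ccc(cc1OCc1ccccc1)[C@H](O)[C@@H](Oc1ccc(cc1O)C(=O)OC)CO[Si](C)(C)C(C)(C)C
F4 | step 12 | methyl 4-{2-[(4S)-4-benzyl-2-thioxo-1,3-thiazolidin-3-yl]-2-oxoethoxy}-3-bromobenzoate | COC(=O)c1ccc(OCC(=O)N2[C@@H](Cc3ccccc3)CSC2=S)c(Br)c1
F5 | step 12 | methyl 4-{[(2S,3R)-1-[(4S)-4-benzyl-2-thioxo-1,3-thiazolidin-3-yl]-3-[(2S,3S)-3-[3,4-bis(benzyloxy)phenyl]-2-[(TBSO)methyl]-2,3-dihydro-1,4-benzodioxin-6-yl]-3-hydroxy-1-oxopropan-2-yl]oxy}-3-bromobenzoate | c1ccccc1COc1ccc(cc1OCc1ccccc1)[C@@H]1Oc2cc(ccc2O[C@H]1CO[Si](C)(C)C(C)(C)C)[C@@H](O)[C@H](Oc1ccc(cc1Br)C(=O)OC)C(=O)N1[C@@H](Cc2ccccc2)CSC1=S
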